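Substrate turns into intermediate on the free catalyst, and the intermediate then either meets coupling partner on the second catalyst and becomes target, or falls to side product.

| setting | beta | zeta | delta | midnight | spring |
|---|---|---|---|---|---|
| substrate | 0.50 M | 0.50 M | 0.50 M | 0.50 M | 0.50 M |
| coupling partner | 0.90 M | 0.90 M | 0.90 M | 0.900 M | 0.900 M |
| free catalyst | 5 mM | 5 mM | 2.5 mM | 5.0 mM | 5.0 mM |
| second catalyst | 6.5 mM | 26 mM | 13 mM | 13 mM | 13 mM |
| temperature | 5 °C | 16 °C | 5 °C | 20 °C | 0 °C |
| remark | run made earlier | run made earlier | run made earlier |  |  |
| time |  |  |  | 6.0 min | 6.0 min |

- beta (time / min: target / %): 1.00: 2.2; 1.33: 3.0; 2.00: 4.7; 3.00: 7.1; 5.00: 12.1; 8.00: 14.0; 12.0: 15.4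
- zeta (time / min: target / %): 0.500: 5.6; 0.667: 7.9; 1.00: 12.5; 1.50: 17.2; 2.50: 24.0; 4.00: 28.7; 6.00: 30.2
- delta (time / min: target / %): 1.00: 2.1; 3.00: 8.7; 6.00: 15.8; 8.00: 19.5; 12.0: 23.3

(scatter of a reading: 0.3 percentage points)

- steps under discussion: coupling partner + second catalyst + intermediate -> second catalyst + target; substrate + free catalyst -> free catalyst + intermediate; intermediate -> side product

1. the flask that comes out highest in amount of target, in percent of the substrate charged, or "all alike" when all lie within 1.5 percentage points (midnight / spring / all alike)
2. target at the end, in percent of the substrate charged, midnight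
3. target at the end, in percent of the substrate charged, spring

Both products leave the same intermediate, so the amount of intermediate cancels from their ratio. We therefore carry ρ, target formed per side product (the selectivity factor), and by the trapping step it scales with the second catalyst. Beta, zeta, midnight and spring share the coupling partner charge 0.900 M.

We count the rest of the charge at the last reading as side product and scale to 13 mM. That reads 0.364 from beta at 5 °C and 0.216 from zeta at 16 °C, and we take both readings as a little low, since the last reading of each run stands higher than the one before it. Letting equal steps of temperature multiply ρ by the same factor gives 0.179 for midnight and, for spring, ρ = 0.461.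

The final shares ρ/(1+ρ) are then 15.2% for midnight and 31.6% for spring. Zeta gained 1.5 percentage points between its last two readings, and midnight is warmer than zeta, so we take midnight as nearly finished at 6.0 min. We take spring, colder than beta, as unfinished at 6.0 min: beta had reached 0.786 of its last reading by 5.00 min, and applying that fraction gives our spring estimate of 24.8%.

The forecast differs somewhat from ours. It names spring as highest, with midnight at 16.5% (12.5% to 21%) and spring at 22.5% (17.5% to 27%). Its ground: “Final yield tracks the second catalyst and falls with warmth.”

The flasks give 16.8% for midnight and 20.7% for spring, so spring stands higher.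

    coupling partner + second catalyst + intermediate → second catalyst + target (k = 0.280 M⁻² s⁻¹, Ea = 45.0 kJ mol⁻¹)
    substrate + free catalyst → free catalyst + intermediate (k = 0.910 M⁻¹ s⁻¹, Ea = 37.0 kJ mol⁻¹)
    intermediate → side product (k = 0.00680 s⁻¹, Ea = 72.0 kJ mol⁻¹)
    (constants at 0 °C)

In spring at 6.00 min, substrate 19.4% and intermediate 14.3% still stand, so 66.3% of the charge has passed the fork. The share from ρ applied to that gives 20.9% of target. Carried to a flask like spring kept at −25 °C, ρ becomes 1.51. That flask holds target 2.09% and side product 1.32% at 6.00 min, a ratio of 1.58.

All runs come from a simulation from invented constants.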